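## Retrosynthetic overview

1. The C6–O ester is made last, by Mitsunobu inversion of the macrocyclic 6-epi alcohol with (2R,3R)-epoxyangelic acid (from angelic acid by Sharpless epoxidation).
2. Key bond C6–C7 closes the ten-membered carbocycle: a CrCl2-mediated intramolecular Barbier addition in which a 3-(bromomethyl)butenolide acts as a lactone homoenolate (nucleophilic β-carbon C7) toward the C6 Z-enal. The same step sets C6 and C7 and unveils the α-methylene lactone.
3. Before that: butenolide by ring-closing metathesis of a C8 2-(bromomethyl)acrylate; 3(2H)-furanone by gold cycloisomerisation of an α'-hydroxy ynone.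
4. The ynone comes from opening (3R,5S)-3-hydroxy-3-methyl-5-vinylbutyrolactone with the acetylide of (Z)-3-methylpent-2-en-4-yn-1-ol; that lactone comes from acrolein and ethyl 2-(bromomethyl)acrylate (asymmetric chromium allylation, then reductive enolate hydroxylation).
5. Ring order: γ-lactone template (opened again) → furanone → butenolide → ten-membered ring (butenolide becomes the α-methylene lactone); the oxirane is built separately and attached last.

Assumption: the SMILES is read as the (4Z,6S,7R,8S,10R) 12,8-olide with a (2R,3R)-2,3-dimethyloxirane-2-carboxylate on O6; germacrane numbering is used throughout (C1 ketone, C2=C3, C4(C15)=C5, C6, C7, C8, C9, C10(C14), C11=C13, C12 lactone carbonyl).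

## Route

Step 1
Reactants: 1 acrolein (prop-2-enal); 2 ethyl 2-(bromomethyl)prop-2-enoate
Product: 4 (5S)-5-ethenyl-3-methylideneoxolan-2-one, via TMS ether of the hydroxy ester 3 (not isolated)
Conditions: CrCl2 (10 mol %), carbazole bis(4-isopropyloxazoline) ligand (12 mol %, the enantiomer that directs Si-face addition), Mn, Me3SiCl, i-Pr2NEt (20 mol %), THF, rt; then 1 M HCl, THF, rt
Reagents that add atoms: none
Why: Chromium-catalysed asymmetric Nozaki–Hiyama–Kishi 2-(alkoxycarbonyl)allylation (Barbier type): the allylchromium from 2 adds through its γ-carbon to the Si face of acrolein inside the chiral ligand sphere, which sets C8 as S, Me3SiCl turns the catalyst over by forming silyl ether 3, and aqueous acid cleaves that ether and closes the γ-lactone.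

Step 2
Reactants: 4 (5S)-5-ethenyl-3-methylideneoxolan-2-one
Product: 6 (3R,5S)-5-ethenyl-3-hydroxy-3-methyloxolan-2-one, via potassium enolate 5 (not isolated)
Conditions: KBH(s-Bu)3, THF, −78 °C; then 2-(phenylsulfonyl)-3-phenyloxaziridine, −78 → −40 °C; aq. NH4Cl
Reagents that add atoms: 2-(phenylsulfonyl)-3-phenyloxaziridine (Davis oxaziridine), O=S(=O)(c1ccccc1)N1OC1c1ccccc1
Why: Conjugate hydride addition to the α-methylene lactone gives enolate 5, and Davis enolate hydroxylation occurs on the face of the planar five-membered enolate anti to the C5 vinyl group (1,3-induction), which sets C10 as R with the hydroxyl trans to vinyl.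

Step 3
Reactants: 6 (3R,5S)-5-ethenyl-3-hydroxy-3-methyloxolan-2-one; 7 (2Z)-3-methylpent-2-en-4-yn-1-ol
Product: 10 (3S,5R,9Z)-3,5-dihydroxy-5,9-dimethyl-11-[(triethylsilyl)oxy]undeca-1,9-dien-7-yn-6-one (open form of its lactol), via TES ether of the enynol 8 (not isolated), via its lithium acetylide 9 (not isolated)
Conditions: 7 (1.3 equiv), n-BuLi, THF, −78 → 0 °C; Et3SiCl, 0 °C; n-BuLi, −78 °C; then 6 pre-treated with LiN(SiMe3)2 (THF, −78 °C), −78 → −40 °C; aq. NH4Cl
Reagents that add atoms: chlorotriethylsilane, CC[Si](Cl)(CC)CC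
Why: Nucleophilic acyl substitution of the lactone by a lithium acetylide stops at the lactol alkoxide (C10 is quaternary, so nothing can enolise) and opens the template to the α'-hydroxy ynone with C8 and C10 untouched and the Z-alkene carried in from 7, while the in situ silylation masks the primary alcohol, which would otherwise cyclise onto the ynone to a furan in the next step.

Step 4
Reactants: 10 (3S,5R,9Z)-3,5-dihydroxy-5,9-dimethyl-11-[(triethylsilyl)oxy]undeca-1,9-dien-7-yn-6-one
Product: 12 (2R)-5-[(2Z)-4-hydroxybut-2-en-2-yl]-2-[(2S)-2-hydroxybut-3-en-1-yl]-2-methylfuran-3(2H)-one, via TES-protected furanone 11 (not isolated)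
Conditions: (p-CF3C6H4)3PAuCl (5 mol %), AgOTf (5 mol %), toluene, rt; then MeOH, PPTS (20 mol %), rt
Reagents that add atoms: none
Why: Gold-catalysed 5-endo-dig cycloisomerisation of an α'-hydroxy ynone (the tertiary hydroxyl adds to the gold-activated β-carbon C3, then protodeauration) gives the 3(2H)-furanone without touching C10, and the acid methanolysis that follows removes the silyl ether once the ynone is gone.

Step 5
Reactants: 12 (2R)-5-[(2Z)-4-hydroxybut-2-en-2-yl]-2-[(2S)-2-hydroxybut-3-en-1-yl]-2-methylfuran-3(2H)-one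
Product: 13 (2Z)-3-{(5R)-5-[(2S)-2-hydroxybut-3-en-1-yl]-5-methyl-4-oxo-4,5-dihydrofuran-2-yl}but-2-enal
Conditions: TEMPO (10 mol %), PhI(OAc)2, CH2Cl2, rt
Reagents that add atoms: none
Why: Oxoammonium (TEMPO/PhI(OAc)2) oxidation is selective for the primary allylic alcohol over the secondary one and leaves Z-allylic systems unisomerised.

Step 6
Reactants: 13 (2Z)-3-{(5R)-5-[(2S)-2-hydroxybut-3-en-1-yl]-5-methyl-4-oxo-4,5-dihydrofuran-2-yl}but-2-enal; 14 2-(bromomethyl)prop-2-enoic acid
Product: 16 (2S)-1-{(2R)-2-methyl-3-oxo-5-[(2Z)-4-oxobut-2-en-2-yl]-2,3-dihydrofuran-2-yl}but-3-en-2-yl 2-(bromomethyl)prop-2-enoate, via 2-(bromomethyl)acryloyl chloride 15 (not isolated)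
Conditions: 14, (COCl)2, DMF (cat.), CH2Cl2, 0 °C → rt, evaporate; then 13, 2,6-lutidine, CH2Cl2, −20 → 0 °C
Reagents that add atoms: none
Why: O-acylation of the secondary allylic alcohol by acid chloride 15 with a hindered pyridine base that does not displace the allylic bromide; C8 keeps its configuration because its C–O bond is not broken.

Step 7
Reactants: 16 (2S)-1-{(2R)-2-methyl-3-oxo-5-[(2Z)-4-oxobut-2-en-2-yl]-2,3-dihydrofuran-2-yl}but-3-en-2-yl 2-(bromomethyl)prop-2-enoate
Product: 17 (2Z)-3-[(5R)-5-{[(2S)-4-(bromomethyl)-5-oxo-2,5-dihydrofuran-2-yl]methyl}-5-methyl-4-oxo-4,5-dihydrofuran-2-yl]but-2-enal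
Conditions: Hoveyda–Grubbs second-generation catalyst RuCl2(H2IMes)(=CH-C6H4-2-O-i-Pr) (10 mol %), 1,4-benzoquinone (20 mol %), toluene (5 mM), 60 °C
Reagents that add atoms: none
Why: Ring-closing metathesis between the vinyl group and the 1,1-disubstituted acrylate closes the five-membered butenolide with loss of ethene, the electron-poor alkenes of the dienal-furanone are inert, and benzoquinone suppresses ruthenium hydride isomerisation of the Z-enal.

Step 8
Reactants: 17 (2Z)-3-[(5R)-5-{[(2S)-4-(bromomethyl)-5-oxo-2,5-dihydrofuran-2-yl]methyl}-5-methyl-4-oxo-4,5-dihydrofuran-2-yl]but-2-enal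
Product: 19 (4Z,6R,7S,8S,10R)-6-hydroxy-1-oxo-3,10-epoxygermacra-2,4,11(13)-trien-12,8-olide (macrocyclic alcohol; C6 epimer of the target carbinol), via allylchromium dichloride 18 (not isolated)
Conditions: CrCl2 (8 equiv), 4 Å MS, THF, rt, 17 added by syringe pump over 12 h (1 mM final); H2O work-up
Reagents that add atoms: none
Why: Proposed new method: CrCl2 inserts into the allylic C–Br bond to give allylchromium 18, a lactone homoenolate equivalent whose nucleophilic carbon C7 is the β-carbon of the butenolide (normally a Michael-acceptor position), and C7 adds to the aldehyde carbon C6 through a six-membered chair transition state in an intramolecular Nozaki–Hiyama–Kishi (Barbier) allylation that closes the ten-membered carbocycle and moves the double bond to the exocyclic methylene; attack on the butenolide face anti to the C9 substituent gives 7S (trans lactone) and the ring-locked E-type allyl unit with the aldehyde substituent pseudo-equatorial gives the anti (6R) carbinol, as in the closest known reactions, the intermolecular Barbier additions of 3-(bromomethyl)butenolides to aldehydes and chromium-mediated allylation macrocyclisations.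

Step 9
Reactants: 20 angelic acid, (2Z)-2-methylbut-2-enoic acid
Product: 21 (2Z)-2-methylbut-2-en-1-ol
Conditions: LiAlH4, Et2O, 0 °C → rt; aq. NaOH work-up
Reagents that add atoms: none
Why: Hydride (LiAlH4) reduction of the carboxylic acid to the primary allylic alcohol, a 1,2-reduction that leaves the Z-alkene geometry intact.

Step 10
Reactants: 21 (2Z)-2-methylbut-2-en-1-ol
Product: 22 [(2S,3R)-2,3-dimethyloxiran-2-yl]methanol
Conditions: Ti(O-i-Pr)4 (10 mol %), L-(+)-diethyl tartrate (12 mol %), t-BuOOH, 4 Å MS, CH2Cl2, −20 °C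
Reagents that add atoms: tert-butyl hydroperoxide, CC(C)(C)OO
Why: Sharpless asymmetric epoxidation: with L-(+)-diethyl tartrate the oxygen is delivered to the alkene face that gives the (2S,3R)-epoxy alcohol (the same face as for nerol), and the syn addition keeps CH2OH and the C3 methyl cis.

Step 11
Reactants: 22 [(2S,3R)-2,3-dimethyloxiran-2-yl]methanol
Product: 23 (2R,3R)-2,3-dimethyloxirane-2-carboxylic acid
Conditions: RuCl3·xH2O (2 mol %), NaIO4, CCl4/MeCN/H2O, rt
Reagents that add atoms: sodium periodate, [Na+].[O-]I(=O)(=O)=O; water, O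
Why: Ruthenium tetroxide oxidation (RuCl3/NaIO4) takes the primary alcohol to the carboxylic acid without touching the oxirane stereocentres, the change of the C2 descriptor from S to R being only a priority change.

Step 12
Reactants: 19 (4Z,6R,7S,8S,10R)-6-hydroxy-1-oxo-3,10-epoxygermacra-2,4,11(13)-trien-12,8-olide; 23 (2R,3R)-2,3-dimethyloxirane-2-carboxylic acid
Product: 24 (4Z,6S,7R,8S,10R)-1-oxo-3,10-epoxygermacra-2,4,11(13)-trien-12,8-olid-6-yl (2R,3R)-2,3-dimethyloxirane-2-carboxylate (CNP0258430.3)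
Conditions: PPh3 and DIAD premixed, toluene, 0 °C; then 19 and 23 (2 equiv), 0 °C → rt
Reagents that add atoms: none
Why: Mitsunobu esterification: the carboxylate of 23 displaces the C6 oxyphosphonium by SN2 with inversion (6R to 6S), which installs the epoxyangelate and corrects C6 in one operation while C7, C8, C10 and the oxirane centres are not involved.

## Compound list

1 | acrolein (prop-2-enal) | C=CC=O | starting material
2 | ethyl 2-(bromomethyl)prop-2-enoate | C=C(CBr)C(=O)OCC | starting material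
3 | ethyl (4S)-2-methylidene-4-[(trimethylsilyl)oxy]hex-5-enoate | C=C[C@@H](O[Si](C)(C)C)CC(=C)C(=O)OCC | intermediate
4 | (5S)-5-ethenyl-3-methylideneoxolan-2-one | C=C[C@@H]1CC(=C)C(=O)O1 | intermediate
5 | potassium (5S)-5-ethenyl-3-methyl-4,5-dihydrofuran-2-olate | C=C[C@@H]1CC(C)=C([O-])O1.[K+] | intermediate
6 | (3R,5S)-5-ethenyl-3-hydroxy-3-methyloxolan-2-one (OH trans to vinyl) | C=C[C@@H]1C[C@@](C)(O)C(=O)O1 | intermediate
7 | (2Z)-3-methylpent-2-en-4-yn-1-ol | C#C/C(C)=C\CO | starting material
8 | triethyl{[(2Z)-3-methylpent-2-en-4-yn-1-yl]oxy}silane | C#C/C(C)=C\CO[Si](CC)(CC)CC | intermediate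
9 | lithium acetylide of 8 | [Li]C#C/C(C)=C\CO[Si](CC)(CC)CC | intermediate
10 | (3S,5R,9Z)-3,5-dihydroxy-5,9-dimethyl-11-[(triethylsilyl)oxy]undeca-1,9-dien-7-yn-6-one | C=C[C@@H](O)C[C@@](C)(O)C(=O)C#C/C(C)=C\CO[Si](CC)(CC)CC | intermediate
11 | (2R)-2-[(2S)-2-hydroxybut-3-en-1-yl]-2-methyl-5-{(2Z)-4-[(triethylsilyl)oxy]but-2-en-2-yl}furan-3(2H)-one | C=C[C@@H](O)C[C@@]1(C)OC(=CC1=O)/C(C)=C\CO[Si](CC)(CC)CC | intermediate
12 | (2R)-5-[(2Z)-4-hydroxybut-2-en-2-yl]-2-[(2S)-2-hydroxybut-3-en-1-yl]-2-methylfuran-3(2H)-one | C=C[C@@H](O)C[C@@]1(C)OC(=CC1=O)/C(C)=C\CO | intermediate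
13 | (2Z)-3-{(5R)-5-[(2S)-2-hydroxybut-3-en-1-yl]-5-methyl-4-oxo-4,5-dihydrofuran-2-yl}but-2-enal | C=C[C@@H](O)C[C@@]1(C)OC(=CC1=O)/C(C)=C\C=O | intermediate
14 | 2-(bromomethyl)prop-2-enoic acid | C=C(CBr)C(=O)O | starting material
15 | 2-(bromomethyl)prop-2-enoyl chloride | C=C(CBr)C(=O)Cl | intermediate
16 | (2S)-1-{(2R)-2-methyl-3-oxo-5-[(2Z)-4-oxobut-2-en-2-yl]-2,3-dihydrofuran-2-yl}but-3-en-2-yl 2-(bromomethyl)prop-2-enoate | C=C[C@@H](OC(=O)C(=C)CBr)C[C@@]1(C)OC(=CC1=O)/C(C)=C\C=O | intermediate
17 | (2Z)-3-[(5R)-5-{[(2S)-4-(bromomethyl)-5-oxo-2,5-dihydrofuran-2-yl]methyl}-5-methyl-4-oxo-4,5-dihydrofuran-2-yl]but-2-enal | BrCC1=C[C@H](C[C@@]2(C)OC(=CC2=O)/C(C)=C\C=O)OC1=O | intermediate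
18 | allylchromium dichloride from 17 (CrCl2 in place of Br) | Cl[Cr](Cl)CC1=C[C@H](C[C@@]2(C)OC(=CC2=O)/C(C)=C\C=O)OC1=O | intermediate
19 | (4Z,6R,7S,8S,10R)-6-hydroxy-1-oxo-3,10-epoxygermacra-2,4,11(13)-trien-12,8-olide | C=C1C(=O)O[C@H]2C[C@@]3(C)OC(=CC3=O)/C(C)=C\[C@@H](O)[C@H]12 | intermediate
20 | angelic acid, (2Z)-2-methylbut-2-enoic acid | C/C=C(/C)C(=O)O | starting material
21 | (2Z)-2-methylbut-2-en-1-ol | C/C=C(/C)CO | intermediate
22 | [(2S,3R)-2,3-dimethyloxiran-2-yl]methanol | OC[C@]1(C)O[C@@H]1C | intermediate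
23 | (2R,3R)-2,3-dimethyloxirane-2-carboxylic acid | OC(=O)[C@]1(C)O[C@@H]1C | intermediate
24 | (4Z,6S,7R,8S,10R)-1-oxo-3,10-epoxygermacra-2,4,11(13)-trien-12,8-olid-6-yl (2R,3R)-2,3-dimethyloxirane-2-carboxylate | C=C1C(=O)O[C@H]2C[C@@]3(C)OC(=CC3=O)/C(C)=C\[C@H](OC(=O)[C@]3(C)O[C@@H]3C)[C@H]12 | target

## Step count and risks

Total steps: 12. Longest linear sequence: 9 (steps 1–8 and 12); steps 9–11 are the side branch to acid 23.

Most likely to fail, in order:

Step 8. The bridged nine-membered oxacycle must close against transannular strain, the allylchromium could react through C13 or intermolecularly, and the C6 outcome rests on a transition-state model. Fallback: reverse the order of the last two ring closures. It sets out from 10, whose secondary hydroxyl is acylated with 15 (2,6-lutidine) to give the ynone 2-(bromomethyl)acrylate F1. Ring-closing metathesis gives the bromobutenolide ynone F2, HF·pyridine gives the Z-enynol F3, and immediate MnO2 oxidation gives the enal F4. CrCl2 under high dilution then closes the ten-membered carbocycle as the unbridged cyclic α'-hydroxy ynone F5. Gold-catalysed transannular 5-endo-dig cyclisation of F5 forms the furanone and comes back to the route at 19.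

Step 7. The allylic bromide on the 1,1-disubstituted acrylate may alkylate or deactivate the ruthenium carbene, and the ring closure has to build a trisubstituted alkene next to a Z-enal. Fallback: take the bromide out of the metathesis and generate the C7 nucleophile another way. It sets out from 13, which is esterified with 2-(acetoxymethyl)acrylic acid (carbodiimide) to the 2-(acetoxymethyl)acrylate F6. Ring-closing metathesis gives the 3-(acetoxymethyl)butenolide F7. F7 is cyclised with Pd(PPh3)4 (zerovalent palladium) and InI, where a π-allylpalladium is transmetalated to an allylindium that attacks the aldehyde through C7. This comes back to the route at 19.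

Step 12. The C6 carbinol is hindered and allylic, the acid is α-quaternary, and free PPh3 can add to the α-methylene lactone. Fallback: oxidation and reduction in place of SN2 inversion. It sets out from 19, which Dess–Martin periodinane oxidises to the C6 ketone F8. NaBH4/CeCl3 at −78 °C is expected to deliver hydride from the exposed face that carried the hydroxyl of 19, giving the 6S alcohol F9. F9 is esterified with 23 under Yamaguchi conditions (2,4,6-trichlorobenzoyl chloride, Et3N, DMAP) with retention, which comes back to the route at 24. The same esterification is used if step 8 delivers F9 directly.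

## Further compounds

F1 | step 8 | (3S,5R,9Z)-5-hydroxy-5,9-dimethyl-6-oxo-11-[(triethylsilyl)oxy]undeca-1,9-dien-7-yn-3-yl 2-(bromomethyl)prop-2-enoate | C=C[C@@H](OC(=O)C(=C)CBr)C[C@@](C)(O)C(=O)C#C/C(C)=C\CO[Si](CC)(CC)CC
F2 | step 8 | (5S)-3-(bromomethyl)-5-{(2R,6Z)-2-hydroxy-2,6-dimethyl-3-oxo-8-[(triethylsilyl)oxy]oct-6-en-4-yn-1-yl}furan-2(5H)-one | BrCC1=C[C@H](C[C@@](C)(O)C(=O)C#C/C(C)=C\CO[Si](CC)(CC)CC)OC1=O
F3 | step 8 | (5S)-3-(bromomethyl)-5-[(2R,6Z)-2,8-dihydroxy-2,6-dimethyl-3-oxooct-6-en-4-yn-1-yl]furan-2(5H)-one | BrCC1=C[C@H](C[C@@](C)(O)C(=O)C#C/C(C)=C\CO)OC1=O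
F4 | step 8 | (2Z,7R)-8-[(2S)-4-(bromomethyl)-5-oxo-2,5-dihydrofuran-2-yl]-7-hydroxy-3,7-dimethyl-6-oxooct-2-en-4-ynal | BrCC1=C[C@H](C[C@@](C)(O)C(=O)C#C/C(C)=C\C=O)OC1=O
F5 | step 8 | (4Z,6R,7S,8S,10R)-6,10-dihydroxy-1-oxogermacra-4,11(13)-dien-2-yn-12,8-olide | C=C1C(=O)O[C@H]2C[C@@](C)(O)C(=O)C#C/C(C)=C\[C@@H](O)[C@H]12
F6 | step 7 | (2S)-1-{(2R)-2-methyl-3-oxo-5-[(2Z)-4-oxobut-2-en-2-yl]-2,3-dihydrofuran-2-yl}but-3-en-2-yl 2-(acetoxymethyl)prop-2-enoate | C=C[C@@H](OC(=O)C(=C)COC(C)=O)C[C@@]1(C)OC(=CC1=O)/C(C)=C\C=O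
F7 | step 7 | [(5S)-5-({(2R)-2-methyl-3-oxo-5-[(2Z)-4-oxobut-2-en-2-yl]-2,3-dihydrofuran-2-yl}methyl)-2-oxo-2,5-dihydrofuran-3-yl]methyl acetate | CC(=O)OCC1=C[C@H](C[C@@]2(C)OC(=CC2=O)/C(C)=C\C=O)OC1=O
F8 | step 12 | (4Z,7R,8S,10R)-1,6-dioxo-3,10-epoxygermacra-2,4,11(13)-trien-12,8-olide | C=C1C(=O)O[C@H]2C[C@@]3(C)OC(=CC3=O)/C(C)=C\C(=O)[C@H]12
F9 | step 12 | (4Z,6S,7S,8S,10R)-6-hydroxy-1-oxo-3,10-epoxygermacra-2,4,11(13)-trien-12,8-olide | C=C1C(=O)O[C@H]2C[C@@]3(C)OC(=CC3=O)/C(C)=C\[C@H](O)[C@H]12
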